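**Retrosynthetic overview**

- The target should arise from its 7,4'-bis(triisopropylsilyl) ether (5-OH free) by buffered fluoride desilylation.
- Ring A is cut back to a 6-diazoacetyl-3-aryl-2,3-dihydropyran-4-one (ring C, C3 already R) and the O-silyl ynol ether of prenylacetylene. A photochemical Wolff rearrangement/vinylketene benzannulation forms C8–C8a (Wolff shift), C7–C8 and C5–C6 ([2+2]) and C4a–C5 (6π closure).
- Feature on which this rests: ring A is a 5,7-dioxygenated benzene whose prenyl group sits on C6, between O5 and O7, with C8 left as CH. Building the ring fixes OH, prenyl and OSi by the polarity of the ynol ether, so the C6/C8 choice of phloroglucinol prenylation never arises; the enolizable C3–H next to C4=O calls for a neutral step.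
- Ring C comes from 6-endo oxa-Michael closure of a β-hydroxy ynone (Weinreb amide plus a propargyl ether acetylide); its C6 CH2OH is oxidized to CO2H and homologated to COCHN2.
- C3 is set by Evans hydroxymethylation of a 3-bromo-4-silyloxyphenylacetyl imide, and the ring B prenyl group follows by Negishi coupling. Ring order: B bought, C in step 8, A in step 13.

Key step: step 13

Assumption: 2-(3-bromo-4-hydroxyphenyl)acetic acid is taken as a catalogue compound (otherwise one bromination from 4-hydroxyphenylacetic acid); the bromide is deliberately kept through the titanium enolate step so that no prenyl alkene meets formaldehyde/TiCl4.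

Abbreviations: prenyl = 3-methylbut-2-en-1-yl; TIPS = triisopropylsilyl; TES = triethylsilyl; TBS = tert-butyldimethylsilyl; ArBr = 3-bromo-4-(TIPS-oxy)phenyl; ArP = 3-prenyl-4-(TIPS-oxy)phenyl.

**Route**

Step 1
Reactants: 1 2-(3-bromo-4-hydroxyphenyl)acetic acid
Product: 3 2-ArBr-acetic acid, via triisopropylsilyl ester 2 (not isolated)
Conditions: TIPSCl (2.3 equiv), imidazole, DMF, rt; then K2CO3, MeOH/THF/H2O, 0 °C; 1 M HCl to pH 3
Reagents that add atoms: chlorotriisopropylsilane, CC(C)[Si](Cl)(C(C)C)C(C)C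
Why: Silylation of phenol and acid followed by selective hydrolysis of the far more labile silyl ester (the aryl TIPS ether should survive brief cold carbonate) is standard silyl protection of a hydroxy acid.

Step 2
Reactants: 3 2-ArBr-acetic acid; 4 (4S)-4-benzyl-1,3-oxazolidin-2-one
Product: 6 (4S)-4-benzyl-3-(2-ArBr-acetyl)-1,3-oxazolidin-2-one, via mixed pivalic anhydride 5 (not isolated)
Conditions: PivCl, Et3N, THF, −20 °C; then 4, LiCl, rt
Reagents that add atoms: none
Why: Mixed-anhydride N-acylation of the oxazolidinone (LiCl/Et3N variant of the Evans acylation) is routine for arylacetic acids and leaves aryl bromide and silyl ether alone.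

Step 3
Reactants: 6 (4S)-4-benzyl-3-(2-ArBr-acetyl)-1,3-oxazolidin-2-one
Product: 8 (4S)-4-benzyl-3-[(2R)-2-ArBr-3-hydroxypropanoyl]-1,3-oxazolidin-2-one, via chlorotitanium enolate 7 (not isolated)
Conditions: TiCl4, iPr2NEt, CH2Cl2, 0 °C; then 1,3,5-trioxane, TiCl4, 0 °C
Reagents that add atoms: 1,3,5-trioxane, C1OCOCO1
Why: Evans titanium-enolate hydroxymethylation: the chelated Z-enolate 7 should be attacked by TiCl4-activated formaldehyde on the face away from the C4 benzyl group, which sets the future C3 as R (same sense as Evans alkylations with the (S)-benzyl auxiliary), and no alkene is present to undergo a Prins reaction.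

Step 4
Reactants: 8 (4S)-4-benzyl-3-[(2R)-2-ArBr-3-hydroxypropanoyl]-1,3-oxazolidin-2-one
Product: 9 (2R)-2-ArBr-3-hydroxy-N-methoxy-N-methylpropanamide
Conditions: MeNH(OMe)·HCl, AlMe3, CH2Cl2, −15 → 0 °C; aq. KNaC4H4O6 work-up
Reagents that add atoms: N,O-dimethylhydroxylamine hydrochloride, CNOC.Cl
Why: Weinreb transamination of a β-hydroxy imide: the aluminium alkoxide of the free hydroxyl steers the aluminium amide to the exocyclic carbonyl, and this weakly basic reagent should not enolize the α-aryl centre.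

Step 5
Reactants: 9 (2R)-2-ArBr-3-hydroxy-N-methoxy-N-methylpropanamide
Product: 10 (2R)-2-ArBr-N-methoxy-N-methyl-3-(TES-oxy)propanamide
Conditions: TESCl, imidazole, CH2Cl2, 0 °C
Reagents that add atoms: chlorotriethylsilane, CC[Si](Cl)(CC)CC
Why: Silyl protection of the primary alcohol prevents alkoxide-triggered retro-aldol or elimination in the two organometallic steps, and the TES ether falls later under the same mild acid that closes ring C.

Step 6
Reactants: 10 (2R)-2-ArBr-N-methoxy-N-methyl-3-(TES-oxy)propanamide; 11 1-bromo-3-methylbut-2-ene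
Product: 12 (2R)-2-ArP-N-methoxy-N-methyl-3-(TES-oxy)propanamide
Conditions: 11, Zn dust, LiCl, THF, 0 °C → rt (prenylzinc bromide); then 10, Pd(OAc)2 (2 mol%), CPhos (4 mol%), THF, rt
Reagents that add atoms: none
Why: Negishi cross-coupling of the aryl bromide with prenylzinc bromide; with the CPhos-ligated palladium catalyst reductive elimination is expected from the primary allyl terminus, giving the linear prenyl arene and not the 1,1-dimethylallyl isomer, and the Weinreb amide should be inert to the organozinc at room temperature.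

Step 7
Reactants: 12 (2R)-2-ArP-N-methoxy-N-methyl-3-(TES-oxy)propanamide; 13 tert-butyldimethyl(prop-2-yn-1-yloxy)silane
Product: 14 (2R)-2-ArP-6-(TBS-oxy)-1-(TES-oxy)hex-4-yn-3-one
Conditions: 13, n-BuLi, THF, −78 °C; then 12, −78 → 0 °C; AcOH, −78 °C
Reagents that add atoms: none
Why: Weinreb ketone synthesis with an alkynyllithium: the chelated tetrahedral adduct should persist until the cold acidic quench, so the ynone is released without base or free N,O-dimethylhydroxylamine and the α-aryl centre is kept.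

Step 8
Reactants: 14 (2R)-2-ArP-6-(TBS-oxy)-1-(TES-oxy)hex-4-yn-3-one
Product: 16 (3R)-6-(hydroxymethyl)-3-ArP-2,3-dihydro-4H-pyran-4-one, via dihydroxy ynone 15 (not isolated)
Conditions: TsOH·H2O (0.2 equiv), MeOH/CH2Cl2 (1:1), 0 °C → rt
Reagents that add atoms: none
Why: Acid-catalysed methanolysis should remove both silyl ethers, and the freed β-hydroxy ynone 15 closes ring C by 6-endo-dig oxa-Michael addition at the only ketone-activated alkyne carbon (the later C8a); the stereocentre takes no part.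

Step 9
Reactants: 16 (3R)-6-(hydroxymethyl)-3-ArP-2,3-dihydro-4H-pyran-4-one
Product: 18 (3R)-4-oxo-3-ArP-3,4-dihydro-2H-pyran-6-carboxylic acid, via aldehyde 17 (not isolated)
Conditions: TEMPO (0.2 equiv), PhI(OAc)2 (2.5 equiv), MeCN/H2O (1:1), rt
Reagents that add atoms: water, O
Why: TEMPO/PhI(OAc)2 oxidation in aqueous acetonitrile: the alcohol goes to the electron-poor aldehyde 17, whose hydrate should be oxidized on to the acid, and the mildly acidic, chlorine-free medium spares the prenyl group, the aryl silyl ether and C3.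

Step 10
Reactants: 18 (3R)-4-oxo-3-ArP-3,4-dihydro-2H-pyran-6-carboxylic acid
Product: 20 (3R)-6-(diazoacetyl)-3-ArP-2,3-dihydro-4H-pyran-4-one, via acid chloride 19 (not isolated)
Conditions: 1-chloro-N,N,2-trimethylprop-1-en-1-amine, CH2Cl2, 0 °C; then CH2N2 (excess), Et2O, 0 °C
Reagents that add atoms: diazomethane, C=[N+]=[N-]
Why: Neutral acid chloride formation with the Ghosez chloroenamine, then acylation of diazomethane (first stage of the Arndt–Eistert sequence) with the excess reagent scavenging HCl; acylation should outrun dipolar cycloaddition to the donor-substituted C5=C6 bond, as it does for 4-pyranone-2-carbonyl chlorides.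

Step 11
Reactants: 21 4-methylpent-3-enoic acid
Product: 22 ethyl 4-methylpent-3-enoate
Conditions: EtI, K2CO3, DMF, rt
Reagents that add atoms: iodoethane, CCI
Why: Carboxylate O-alkylation under mild base avoids the acid-promoted lactonization and conjugation of this β,γ-unsaturated acid.

Step 12
Reactants: 22 ethyl 4-methylpent-3-enoate
Product: 25 triisopropyl[(5-methylhex-4-en-1-yn-1-yl)oxy]silane, via dibromo enolate 23 (not isolated), via lithium ynolate 24 (not isolated)
Conditions: CH2Br2, lithium 2,2,6,6-tetramethylpiperidide, THF, −78 °C; then LiN(SiMe3)2, n-BuLi, −78 °C → rt; then TIPSCl, −78 → 0 °C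
Reagents that add atoms: dibromomethane, BrCBr; chlorotriisopropylsilane, CC(C)[Si](Cl)(C(C)C)C(C)C
Why: Kowalski ester homologation stopped at the ynolate: LiCHBr2 adds to the ester, bromine–lithium exchange on dibromo enolate 23 triggers a 1,2-shift to ynolate 24, and the bulky TIPSCl should silylate on oxygen to give the siloxyalkyne.

Step 13
Reactants: 20 (3R)-6-(diazoacetyl)-3-ArP-2,3-dihydro-4H-pyran-4-one; 25 triisopropyl[(5-methylhex-4-en-1-yn-1-yl)oxy]silane
Product: 30 (3R)-5-hydroxy-6-prenyl-3-ArP-7-(TIPS-oxy)-2,3-dihydro-4H-chromen-4-one, via vinylketene 26 (not isolated), via vinylcyclobutenone 27 (not isolated), via dienylketene 28 (not isolated), via cyclohexadienone 29 (not isolated)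
Conditions: 25 (1.3 equiv), hν (medium-pressure Hg lamp, Pyrex filter), degassed ClCH2CH2Cl, 20 °C; then 80 °C in the dark
Reagents that add atoms: none
Why: Light expels N2 from 20 and the photochemical Wolff rearrangement shifts the pyranyl carbon onto the diazo carbon, giving vinylketene 26 and with it the C8–C8a bond. The electrophilic ketene carbon then joins the nucleophilic, prenyl-bearing carbon of siloxyalkyne 25 in a regiospecific [2+2] cycloaddition to cyclobutenone 27 (C5–C6 and C7–C8), which opens by 4π electrocyclic cleavage to dienylketene 28. Ring A closes by thermally allowed 6π electrocyclization of 28 onto the nucleophilic α-carbon of the vinylogous ester (C4a–C5), and dienone 29 tautomerizes to the phenol; the closest known reaction type is the Danheiser benzannulation in its diazoketone (photo-Wolff) form with siloxyalkynes. No stereocentre is created; C3 is only carried, and the base- and acid-free medium is what should keep it from enolizing. The step needs regiocontrol (prenyl at C6 between OH and OSi, never at C8), secured by the polarity of the O-silyl ynol ether, and chemoselectivity for the Wolff pathway over enone photochemistry, secured by the fast N2 loss from the excited diazoketone and by Pyrex-filtered light. The final heating should convert any remaining 27 into 30, whose chelated 5-OH is a poor trap for ketene.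

Step 14
Reactants: 30 (3R)-5-hydroxy-6-prenyl-3-ArP-7-(TIPS-oxy)-2,3-dihydro-4H-chromen-4-one
Product: 31 (3R)-5,7-dihydroxy-3-[4-hydroxy-3-prenylphenyl]-6-prenyl-2,3-dihydro-4H-chromen-4-one (target)
Conditions: Bu4NF, AcOH (1:1), THF, 0 °C
Reagents that add atoms: none
Why: Fluoride cleavage of the two aryl silyl ethers under acetic acid buffering keeps the medium near neutral, so the enolizable C3 centre should hold and, with no strong acid present, the prenyl groups should not cyclize onto the phenols.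

**Compound list**

1 | 2-(3-bromo-4-hydroxyphenyl)acetic acid | OC(=O)Cc1ccc(O)c(Br)c1 | starting material
2 | triisopropylsilyl 2-[3-bromo-4-(triisopropylsilyloxy)phenyl]acetate | CC(C)[Si](OC(=O)Cc1ccc(O[Si](C(C)C)(C(C)C)C(C)C)c(Br)c1)(C(C)C)C(C)C | intermediate
3 | 2-[3-bromo-4-(triisopropylsilyloxy)phenyl]acetic acid | OC(=O)Cc1ccc(O[Si](C(C)C)(C(C)C)C(C)C)c(Br)c1 | intermediate
4 | (4S)-4-benzyl-1,3-oxazolidin-2-one | O=C1N[C@@H](Cc2ccccc2)CO1 | starting material
5 | 2-[3-bromo-4-(triisopropylsilyloxy)phenyl]acetic pivalic anhydride | CC(C)(C)C(=O)OC(=O)Cc1ccc(O[Si](C(C)C)(C(C)C)C(C)C)c(Br)c1 | intermediate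
6 | (4S)-4-benzyl-3-{2-[3-bromo-4-(triisopropylsilyloxy)phenyl]acetyl}-1,3-oxazolidin-2-one | O=C(Cc1ccc(O[Si](C(C)C)(C(C)C)C(C)C)c(Br)c1)N1[C@@H](Cc2ccccc2)COC1=O | intermediate
7 | trichlorotitanium (Z)-enolate of 6 | Cl[Ti](Cl)(Cl)O/C(=C\c1ccc(O[Si](C(C)C)(C(C)C)C(C)C)c(Br)c1)N1[C@@H](Cc2ccccc2)COC1=O | intermediate
8 | (4S)-4-benzyl-3-{(2R)-2-[3-bromo-4-(triisopropylsilyloxy)phenyl]-3-hydroxypropanoyl}-1,3-oxazolidin-2-one | OC[C@@H](c1ccc(O[Si](C(C)C)(C(C)C)C(C)C)c(Br)c1)C(=O)N1[C@@H](Cc2ccccc2)COC1=O | intermediate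
9 | (2R)-2-[3-bromo-4-(triisopropylsilyloxy)phenyl]-3-hydroxy-N-methoxy-N-methylpropanamide | OC[C@@H](c1ccc(O[Si](C(C)C)(C(C)C)C(C)C)c(Br)c1)C(=O)N(C)OC | intermediate
10 | (2R)-2-[3-bromo-4-(triisopropylsilyloxy)phenyl]-N-methoxy-N-methyl-3-(triethylsilyloxy)propanamide | CC[Si](CC)(CC)OC[C@@H](c1ccc(O[Si](C(C)C)(C(C)C)C(C)C)c(Br)c1)C(=O)N(C)OC | intermediate
11 | 1-bromo-3-methylbut-2-ene | CC(C)=CCBr | starting material
12 | (2R)-N-methoxy-N-methyl-2-[3-(3-methylbut-2-en-1-yl)-4-(triisopropylsilyloxy)phenyl]-3-(triethylsilyloxy)propanamide | CC[Si](CC)(CC)OC[C@@H](c1ccc(O[Si](C(C)C)(C(C)C)C(C)C)c(CC=C(C)C)c1)C(=O)N(C)OC | intermediate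
13 | tert-butyldimethyl(prop-2-yn-1-yloxy)silane | C#CCO[Si](C)(C)C(C)(C)C | starting material
14 | (2R)-6-(tert-butyldimethylsilyloxy)-2-[3-(3-methylbut-2-en-1-yl)-4-(triisopropylsilyloxy)phenyl]-1-(triethylsilyloxy)hex-4-yn-3-one | CC[Si](CC)(CC)OC[C@@H](c1ccc(O[Si](C(C)C)(C(C)C)C(C)C)c(CC=C(C)C)c1)C(=O)C#CCO[Si](C)(C)C(C)(C)C | intermediate
15 | (2R)-1,6-dihydroxy-2-[3-(3-methylbut-2-en-1-yl)-4-(triisopropylsilyloxy)phenyl]hex-4-yn-3-one | OC[C@@H](c1ccc(O[Si](C(C)C)(C(C)C)C(C)C)c(CC=C(C)C)c1)C(=O)C#CCO | intermediate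
16 | (3R)-6-(hydroxymethyl)-3-[3-(3-methylbut-2-en-1-yl)-4-(triisopropylsilyloxy)phenyl]-2,3-dihydro-4H-pyran-4-one | CC(C)=CCc1cc([C@@H]2COC(CO)=CC2=O)ccc1O[Si](C(C)C)(C(C)C)C(C)C | intermediate
17 | (3R)-3-[3-(3-methylbut-2-en-1-yl)-4-(triisopropylsilyloxy)phenyl]-4-oxo-3,4-dihydro-2H-pyran-6-carbaldehyde | CC(C)=CCc1cc([C@@H]2COC(C=O)=CC2=O)ccc1O[Si](C(C)C)(C(C)C)C(C)C | intermediate
18 | (3R)-3-[3-(3-methylbut-2-en-1-yl)-4-(triisopropylsilyloxy)phenyl]-4-oxo-3,4-dihydro-2H-pyran-6-carboxylic acid | CC(C)=CCc1cc([C@@H]2COC(C(=O)O)=CC2=O)ccc1O[Si](C(C)C)(C(C)C)C(C)C | intermediate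
19 | (3R)-3-[3-(3-methylbut-2-en-1-yl)-4-(triisopropylsilyloxy)phenyl]-4-oxo-3,4-dihydro-2H-pyran-6-carbonyl chloride | CC(C)=CCc1cc([C@@H]2COC(C(=O)Cl)=CC2=O)ccc1O[Si](C(C)C)(C(C)C)C(C)C | intermediate
20 | (3R)-6-(diazoacetyl)-3-[3-(3-methylbut-2-en-1-yl)-4-(triisopropylsilyloxy)phenyl]-2,3-dihydro-4H-pyran-4-one | CC(C)=CCc1cc([C@@H]2COC(C(=O)C=[N+]=[N-])=CC2=O)ccc1O[Si](C(C)C)(C(C)C)C(C)C | intermediate
21 | 4-methylpent-3-enoic acid | CC(C)=CCC(=O)O | starting material
22 | ethyl 4-methylpent-3-enoate | CCOC(=O)CC=C(C)C | intermediate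
23 | lithium enolate of 1,1-dibromo-5-methylhex-4-en-2-one | [Li+].[O-]C(CC=C(C)C)=C(Br)Br | intermediate
24 | lithium 5-methylhex-4-en-1-yn-1-olate | [Li+].[O-]C#CCC=C(C)C | intermediate
25 | triisopropyl[(5-methylhex-4-en-1-yn-1-yl)oxy]silane | CC(C)=CCC#CO[Si](C(C)C)(C(C)C)C(C)C | intermediate
26 | (3R)-3-[3-(3-methylbut-2-en-1-yl)-4-(triisopropylsilyloxy)phenyl]-6-(2-oxoethenyl)-2,3-dihydro-4H-pyran-4-one | CC(C)=CCc1cc([C@@H]2COC(C=C=O)=CC2=O)ccc1O[Si](C(C)C)(C(C)C)C(C)C | intermediate
27 | (3R)-6-[3-(3-methylbut-2-en-1-yl)-4-oxo-2-(triisopropylsilyloxy)cyclobut-2-en-1-yl]-3-[3-(3-methylbut-2-en-1-yl)-4-(triisopropylsilyloxy)phenyl]-2,3-dihydro-4H-pyran-4-one (either configuration at the cyclobutene CH) | CC(C)=CCc1cc([C@@H]2COC(C3C(=O)C(CC=C(C)C)=C3O[Si](C(C)C)(C(C)C)C(C)C)=CC2=O)ccc1O[Si](C(C)C)(C(C)C)C(C)C | intermediate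
28 | (3R)-6-[(1E)-3-(3-methylbut-2-en-1-yl)-4-oxo-2-(triisopropylsilyloxy)buta-1,3-dien-1-yl]-3-[3-(3-methylbut-2-en-1-yl)-4-(triisopropylsilyloxy)phenyl]-2,3-dihydro-4H-pyran-4-one | CC(C)=CCc1cc([C@@H]2COC(/C=C(O[Si](C(C)C)(C(C)C)C(C)C)\C(CC=C(C)C)=C=O)=CC2=O)ccc1O[Si](C(C)C)(C(C)C)C(C)C | intermediate
29 | (3R)-6-(3-methylbut-2-en-1-yl)-3-[3-(3-methylbut-2-en-1-yl)-4-(triisopropylsilyloxy)phenyl]-7-(triisopropylsilyloxy)-2,3-dihydro-4H-chromene-4,5(4aH)-dione (either configuration at C4a) | CC(C)=CCc1cc([C@@H]2COC3=CC(O[Si](C(C)C)(C(C)C)C(C)C)=C(CC=C(C)C)C(=O)C3C2=O)ccc1O[Si](C(C)C)(C(C)C)C(C)C | intermediate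
30 | (3R)-5-hydroxy-6-(3-methylbut-2-en-1-yl)-3-[3-(3-methylbut-2-en-1-yl)-4-(triisopropylsilyloxy)phenyl]-7-(triisopropylsilyloxy)-2,3-dihydro-4H-chromen-4-one | CC(C)=CCc1cc([C@@H]2COc3cc(O[Si](C(C)C)(C(C)C)C(C)C)c(CC=C(C)C)c(O)c3C2=O)ccc1O[Si](C(C)C)(C(C)C)C(C)C | intermediate
31 | (3R)-5,7-dihydroxy-3-[4-hydroxy-3-(3-methylbut-2-en-1-yl)phenyl]-6-(3-methylbut-2-en-1-yl)-2,3-dihydro-4H-chromen-4-one | CC(C)=CCc1cc([C@@H]2COc3cc(O)c(CC=C(C)C)c(O)c3C2=O)ccc1O | target

**Step count and risks**

Total steps: 14. Longest linear sequence: 12 (steps 1–10, 13, 14).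

The three steps most likely to fail, riskiest first:

Step 13. The dihydropyranone enone is a second chromophore in 20, 26 and 27. Excitation there could divert material into [2+2] photocycloaddition of C5=C6 with the ynol ether or a prenyl alkene, or the ketene could be lost to adventitious nucleophiles before ring A closes.

The fallback brings ring A in as a preformed, symmetrical phloroglucinol unit and installs the C6 prenyl group last. It sets out from 12 and returns at 30, before step 14: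
- The aryllithium from 1,3,5-tris(methoxymethoxy)benzene F1 (from phloroglucinol, MOMCl and iPr2NEt; lithiated with n-BuLi and transmetallated with CeCl3 to curb enolization) would add to the Weinreb amide to give (2R)-2-ArP-3-(TES-oxy)-1-[2,4,6-tris(methoxymethoxy)phenyl]propan-1-one F2.
- HCl in MeOH at 0 °C would remove the three MOM groups and the TES ether to give (2R)-3-hydroxy-2-ArP-1-(2,4,6-trihydroxyphenyl)propan-1-one F3.
- Mitsunobu etherification (PPh3, DIAD, THF, 0 °C) would close ring C onto either of the two equivalent ortho hydroxyls to give (3R)-5,7-dihydroxy-3-ArP-2,3-dihydro-4H-chromen-4-one F4.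
- TIPSCl/imidazole would silylate the non-chelated 7-OH to give (3R)-5-hydroxy-3-ArP-7-(TIPS-oxy)-2,3-dihydro-4H-chromen-4-one F5.
- BnMe3N·ICl2 with CaCO3 in CH2Cl2/MeOH would iodinate ortho to the chelated 5-OH to give (3R)-5-hydroxy-6-iodo-3-ArP-7-(TIPS-oxy)-2,3-dihydro-4H-chromen-4-one F6.
- Stille coupling with tributyl(3-methylbut-2-en-1-yl)stannane under Pd(PPh3)4 in DMF would deliver 30.

Step 8. Acid-catalysed enolization of the α-aryl ynone could erode the C3 configuration, and loss of water from the β-hydroxy ketone to an α-methylene ynone could compete with ring closure.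

The fallback closes ring C by amine addition and addition–elimination instead of direct acid-catalysed oxa-Michael closure. It sets out from 14 and returns at 16. Et2NH in EtOH at 0 °C would add rapidly to the ynone to give the vinylogous amide (2R,4E)-6-(TBS-oxy)-5-(diethylamino)-2-ArP-1-(TES-oxy)hex-4-en-3-one F7, in which the C–H next to the carbonyl is far less acidic and dehydration is suppressed. Pyridinium p-toluenesulfonate in MeOH would then remove both silyl ethers, and the primary hydroxyl would displace diethylamine to give 16.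

Step 12. LiCHBr2 may deprotonate the doubly activated CH2 of 22 (allylic and α to the ester) instead of adding to the carbonyl, and the skipped enyne unit may isomerize under the excess alkyllithium.

The fallback makes the ynolate by oxidation of an acetylide instead of ester homologation. It sets out from 11 and returns at 24 and then 25. CuCl-catalysed coupling of 11 with HC≡CMgBr in THF would give 5-methylhex-4-en-1-yne F8. Its lithium acetylide (n-BuLi, THF, −78 °C) would be oxidized with lithium tert-butyl peroxide (from t-BuOOH and LiN(SiMe3)2) to the same ynolate 24, and TIPSOTf would give 25.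

Further compounds
F1 | step 13 | 1,3,5-tris(methoxymethoxy)benzene | COCOc1cc(OCOC)cc(OCOC)c1
F2 | step 13 | (2R)-2-[3-(3-methylbut-2-en-1-yl)-4-(triisopropylsilyloxy)phenyl]-3-(triethylsilyloxy)-1-[2,4,6-tris(methoxymethoxy)phenyl]propan-1-one | CC[Si](CC)(CC)OC[C@@H](c1ccc(O[Si](C(C)C)(C(C)C)C(C)C)c(CC=C(C)C)c1)C(=O)c1c(OCOC)cc(OCOC)cc1OCOC
F3 | step 13 | (2R)-3-hydroxy-2-[3-(3-methylbut-2-en-1-yl)-4-(triisopropylsilyloxy)phenyl]-1-(2,4,6-trihydroxyphenyl)propan-1-one | OC[C@@H](c1ccc(O[Si](C(C)C)(C(C)C)C(C)C)c(CC=C(C)C)c1)C(=O)c1c(O)cc(O)cc1O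
F4 | step 13 | (3R)-5,7-dihydroxy-3-[3-(3-methylbut-2-en-1-yl)-4-(triisopropylsilyloxy)phenyl]-2,3-dihydro-4H-chromen-4-one | CC(C)=CCc1cc([C@@H]2COc3cc(O)cc(O)c3C2=O)ccc1O[Si](C(C)C)(C(C)C)C(C)C
F5 | step 13 | (3R)-5-hydroxy-3-[3-(3-methylbut-2-en-1-yl)-4-(triisopropylsilyloxy)phenyl]-7-(triisopropylsilyloxy)-2,3-dihydro-4H-chromen-4-one | CC(C)=CCc1cc([C@@H]2COc3cc(O[Si](C(C)C)(C(C)C)C(C)C)cc(O)c3C2=O)ccc1O[Si](C(C)C)(C(C)C)C(C)C
F6 | step 13 | (3R)-5-hydroxy-6-iodo-3-[3-(3-methylbut-2-en-1-yl)-4-(triisopropylsilyloxy)phenyl]-7-(triisopropylsilyloxy)-2,3-dihydro-4H-chromen-4-one | CC(C)=CCc1cc([C@@H]2COc3cc(O[Si](C(C)C)(C(C)C)C(C)C)c(I)c(O)c3C2=O)ccc1O[Si](C(C)C)(C(C)C)C(C)C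
F7 | step 8 | (2R,4E)-6-(tert-butyldimethylsilyloxy)-5-(diethylamino)-2-[3-(3-methylbut-2-en-1-yl)-4-(triisopropylsilyloxy)phenyl]-1-(triethylsilyloxy)hex-4-en-3-one | CC[Si](CC)(CC)OC[C@@H](c1ccc(O[Si](C(C)C)(C(C)C)C(C)C)c(CC=C(C)C)c1)C(=O)/C=C(\CO[Si](C)(C)C(C)(C)C)N(CC)CC
F8 | step 12 | 5-methylhex-4-en-1-yne | CC(C)=CCC#C
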